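**Remark on labels:** atom labels follow the atom order of the target SMILES: C6 = lactone O–CH, C7 = lactone β-CH, C8 = CH(OH), C20 = CH(OAc), C25/C28 = epoxide C(Me)/CH, C2/C1/C3 = lactone α-C, exo-CH2 and C=O.

## Retrosynthetic overview

- The γ-lactone (O5–C6–C7–C2–C3) is taken off last. The C6(O)–C7(C)–C8(OH) triad (trans lactone) is what results when the erythro C6-hydroxy-C7,C8-epoxide is opened at C7 with inversion by a carbon nucleophile tethered to O5. This leads back to the lactone-free 14-membered bis-epoxy carbocycle 27, diethylphosphonoacetic acid and CH2O.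
- The 14-membered ring is closed at C6–C7 by an alkenylzinc/aldehyde macrocyclisation of ynal 23; the new C6 hydroxyl then directs epoxidation of C7=C8.
- The open chain is built by C13–C14 Negishi coupling, C18–C19 alanate/ethylene oxide opening and C20–C25 asymmetric alkenylzinc addition. Zr-catalysed carboalumination sets both trisubstituted E-alkenes; Sharpless epoxidation from the primary C6–OH sets C25/C28.
- Ring order: oxirane C25–C28, then the 14-membered ring, then oxirane C7–C8, then the lactone.

Key step: step 16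

## Route

Step 1
Reactants: 1 ethynyltriisopropylsilane; 2 propargyl bromide
Product: 4 triisopropyl(penta-1,4-diyn-1-yl)silane, via alkynylmagnesium bromide 3 (not isolated)
Conditions: EtMgBr, THF, 0 °C to rt; CuCl (cat.), then 2, 50 °C
Reagents that add atoms: none
Why: Copper-catalysed SN2 coupling of an alkynyl Grignard with a propargylic bromide is the standard entry to skipped diynes, and the TIPS group keeps the two alkyne termini distinct for the rest of the route.

Step 2
Reactants: 4 triisopropyl(penta-1,4-diyn-1-yl)silane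
Product: 6 (E)-(5-iodo-4-methylpent-4-en-1-yn-1-yl)triisopropylsilane, via alkenylalane 5 (not isolated)
Conditions: Me3Al, Cp2ZrCl2 (cat.), CH2Cl2, 0 °C to rt; then I2, THF, -30 °C
Reagents that add atoms: trimethylaluminium C[Al](C)C; iodine II
Why: Zr-catalysed syn-carboalumination (Negishi) occurs only at the terminal alkyne (silyl alkynes are inert) and iodinolysis with retention fixes the C11=C13 E-geometry.

Step 3
Reactants: 6 (E)-(5-iodo-4-methylpent-4-en-1-yn-1-yl)triisopropylsilane; 7 (4-bromobut-1-yn-1-yl)trimethylsilane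
Product: 9 (E)-triisopropyl[4-methyl-9-(trimethylsilyl)non-4-ene-1,8-diyn-1-yl]silane, via alkylzinc bromide 8 (not isolated)
Conditions: 7, Zn dust, I2 (cat.), DMA, 70 °C; then 6, Pd(dppf)Cl2 (cat.), THF, rt to 45 °C
Reagents that add atoms: none
Why: sp3–sp2 Negishi coupling of a homopropargylic zinc reagent with an alkenyl iodide forms C13–C14 with retention of the E-alkene.

Step 4
Reactants: 9 (E)-triisopropyl[4-methyl-9-(trimethylsilyl)non-4-ene-1,8-diyn-1-yl]silane
Product: 10 (E)-triisopropyl(4-methylnon-4-ene-1,8-diyn-1-yl)silane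
Conditions: K2CO3, MeOH, rt
Reagents that add atoms: none
Why: Methanolysis removes the alkynyl TMS group selectively because the alkynyl TIPS group is stable to K2CO3/MeOH.

Step 5
Reactants: 10 (E)-triisopropyl(4-methylnon-4-ene-1,8-diyn-1-yl)silane
Product: 13 (3E,7E)-4,8-dimethyl-11-(triisopropylsilyl)undeca-3,7-dien-10-yn-1-ol, via alkenylalane 11 (not isolated), via lithium alanate 12 (not isolated)
Conditions: Me3Al, Cp2ZrCl2 (cat.), CH2Cl2, 0 °C to rt; solvent exchange to hexane/THF; n-BuLi, -78 to 0 °C; ethylene oxide, 0 °C to rt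
Reagents that add atoms: trimethylaluminium C[Al](C)C; ethylene oxide C1CO1
Why: A second Negishi carboalumination sets the C16=C18 E-alkene and the derived alkenylalanate opens ethylene oxide to give the homoallylic alcohol (C19–C20).

Step 6
Reactants: 13 (3E,7E)-4,8-dimethyl-11-(triisopropylsilyl)undeca-3,7-dien-10-yn-1-ol
Product: 14 (3E,7E)-4,8-dimethyl-11-(triisopropylsilyl)undeca-3,7-dien-10-ynal
Conditions: Dess–Martin periodinane, NaHCO3, CH2Cl2, 0 °C; used crude
Reagents that add atoms: none
Why: Buffered Dess–Martin oxidation gives the β,γ-unsaturated aldehyde without migration of the double bond into conjugation.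

Step 7
Reactants: 15 but-2-yn-1-ol
Product: 16 (but-2-yn-1-yloxy)(tert-butyl)dimethylsilane
Conditions: TBSCl, imidazole, CH2Cl2, rt
Reagents that add atoms: tert-butyldimethylsilyl chloride CC(C)(C)[Si](C)(C)Cl
Why: Standard silylation masks the hydroxyl that later becomes the directing C6–OH.

Step 8
Reactants: 14 (3E,7E)-4,8-dimethyl-11-(triisopropylsilyl)undeca-3,7-dien-10-ynal; 16 (but-2-yn-1-yloxy)(tert-butyl)dimethylsilane
Product: 19 (2E,4R,6E,10E)-1-(tert-butyldimethylsilyloxy)-3,7,11-trimethyl-14-(triisopropylsilyl)tetradeca-2,6,10-trien-13-yn-4-ol (C20 = R), via alkenylzirconocene chloride 17 (not isolated), via alkenyl(methyl)zinc 18 (not isolated)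
Conditions: 16, Cp2Zr(H)Cl, CH2Cl2, rt; Me2Zn, toluene, -65 °C; (−)-MIB (10 mol %); then 14, -30 to 0 °C
Reagents that add atoms: none
Why: syn-Hydrozirconation should place Zr on the methyl-bearing alkyne carbon (remote from CH2OTBS), and Zr-to-Zn transmetalation followed by amino-alcohol-catalysed alkenylzinc addition forms C20–C25 with the E-alkene. (−)-MIB is expected to give the 20R carbinol (the same aldehyde face as in its dialkylzinc additions); (+)-MIB is used should the sense be opposite.

Step 9
Reactants: 19 the 20R allylic alcohol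
Product: 20 (2E,4R,6E,10E)-1-(tert-butyldimethylsilyloxy)-3,7,11-trimethyl-14-(triisopropylsilyl)tetradeca-2,6,10-trien-13-yn-4-yl acetate
Conditions: Ac2O, pyridine, DMAP (cat.), CH2Cl2, 0 °C to rt
Reagents that add atoms: acetic anhydride CC(=O)OC(C)=O
Why: Acetylation installs the C20 acetate of the target with retention and removes the secondary allylic hydroxyl as a competing director for the later epoxidation.

Step 10
Reactants: 20 the silyl ether/silyl alkyne acetate
Product: 21 (2E,4R,6E,10E)-4-acetoxy-3,7,11-trimethyltetradeca-2,6,10-trien-13-yn-1-ol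
Conditions: TBAF, AcOH, THF, 0 °C to rt
Reagents that add atoms: none
Why: Buffered fluoride cleaves the primary TBS ether and the alkynyl TIPS group in one operation while the acetate is retained.

Step 11
Reactants: 21 the primary allylic alcohol
Product: 22 (1R,3E,7E)-1-[(2S,3S)-3-(hydroxymethyl)-2-methyloxiran-2-yl]-4,8-dimethylundeca-3,7-dien-10-yn-1-yl acetate (20R,25S,28S)
Conditions: Ti(Oi-Pr)4 (cat.), L-(+)-DET, t-BuOOH, 4 Å MS, CH2Cl2, -20 °C
Reagents that add atoms: tert-butyl hydroperoxide CC(C)(C)OO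
Why: Sharpless asymmetric epoxidation acts only on the allylic-alcohol alkene. L-(+)-tartrate delivers oxygen to the face that gives the (2S,3S)-epoxide of a geraniol-type 3-methyl-2-en-1-ol, which here is 25S,28S, under reagent control.

Step 12
Reactants: 22 the epoxy alcohol
Product: 23 (1R,3E,7E)-1-[(2S,3R)-3-formyl-2-methyloxiran-2-yl]-4,8-dimethylundeca-3,7-dien-10-yn-1-yl acetate (same spatial arrangement as 22)
Conditions: Dess–Martin periodinane, NaHCO3, CH2Cl2, 0 °C
Reagents that add atoms: none
Why: Buffered Dess–Martin oxidation gives the α,β-epoxy aldehyde without epimerisation or epoxide opening.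

Step 13
Reactants: 23 the epoxy ynal
Product: 26 14-membered allylic alcohol (6S,20R,25S,28S; 7E,11E,16E): 2-hydroxy-6,10,14-trimethyl-15-oxabicyclo[12.1.0]pentadeca-3,6,10-trien-13-yl acetate, via alkenylborane 24 (not isolated), via alkenyl(ethyl)zinc 25 (not isolated)
Conditions: (c-C6H11)2BH, hexane/toluene, 0 °C; then slow addition to Et2Zn, (−)-DAIB (5 mol %), hexane, rt, final 5 mM; aq. NH4Cl
Reagents that add atoms: none
Why: Hydroboration of the terminal alkyne, B-to-Zn exchange and amino-alcohol-catalysed intramolecular alkenylzinc addition to the aldehyde closes the ring (14-exo-trig) with an E-C7=C8 alkene, as known for macrocyclic allylic alcohols from ω-alkynals. (−)-DAIB is chosen for the 6S carbinol, and any 6R epimer is not consumed in step 14.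

Step 14
Reactants: 26 the macrocyclic allylic alcohol
Product: 27 bis-epoxy alcohol (6S,7R,8R,20R,25S,28S): 26 with an additional trans-C7–C8 oxirane erythro to the C6 hydroxyl
Conditions: Ti(Oi-Pr)4 (1 equiv), D-(−)-DIPT (1.2 equiv), t-BuOOH, 4 Å MS, CH2Cl2, -20 °C
Reagents that add atoms: tert-butyl hydroperoxide CC(C)(C)OO
Why: Sharpless epoxidation of a secondary E-allylic alcohol is strongly erythro-selective. With D-(−)-tartrate the 6S alcohol is the fast-reacting, matched substrate and gives the 7R,8R oxirane; the two remote trisubstituted alkenes are not touched.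

Step 15
Reactants: 27 the bis-epoxy alcohol; 28 diethylphosphonoacetic acid
Product: 29 diethylphosphonoacetate ester of 27 at O5 (no stereocentre touched)
Conditions: DCC, DMAP (cat.), CH2Cl2, 0 °C to rt
Reagents that add atoms: none
Why: Steglich esterification attaches the two-carbon nucleophile (C2, C3) to the oxygen that becomes the lactone oxygen.

Step 16
Reactants: 29 the phosphonoacetate ester
Product: 31 michaolide F, via α-phosphono lactone 30 (not isolated)
Conditions: NaH, THF, 0 to 40 °C; then (CH2O)n, rt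
Reagents that add atoms: formaldehyde C=O
Why: Proposed new method: deprotonation of the phosphonoacetate gives a stabilised carbanion held on O5 that opens the C7–C8 oxirane at C7 from the rear (SN2, 5-exo-tet) to close the γ-lactone; proton transfer from the new α-phosphono lactone to the C8 alkoxide then gives the phosphonate anion, which olefinates formaldehyde (Horner–Wadsworth–Emmons), so the C2–C7 bond, the lactone ring, the exo-methylene group and the free C8 hydroxyl are formed in one flask. The closest known reactions are the intermolecular opening of epoxides by sodium triethyl phosphonoacetate to α-phosphono-γ-lactones followed by formaldehyde methylenation, and intramolecular 5-exo epoxide openings by tethered stabilised carbanions; the ester-tethered, lactone-forming variant on a 2,3-epoxy alcohol is the new element. C7 is set by inversion of the Sharpless-defined C7–O bond and C8 keeps its oxirane configuration, which turns the erythro epoxy alcohol into the trans lactone, as in the target. The step needs attack at C7 rather than C8 (5-exo over 6-endo) and rather than C28 of the second oxirane, which is also 5-exo but is flanked by the fully substituted C25 whose methyl is cis to C6, and should therefore be the slower SN2 site. The ester has to react through its s-cis rotamer, which is the main kinetic uncertainty; a less coordinating counter-ion (KHMDS, 18-crown-6) is the lever.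

## Compound list

1 | ethynyltriisopropylsilane | C#C[Si](C(C)C)(C(C)C)C(C)C | starting material
2 | propargyl bromide | C#CCBr | starting material
3 | [(triisopropylsilyl)ethynyl]magnesium bromide | CC(C)[Si](C#C[Mg]Br)(C(C)C)C(C)C | intermediate
4 | triisopropyl(penta-1,4-diyn-1-yl)silane | C#CCC#C[Si](C(C)C)(C(C)C)C(C)C | intermediate
5 | (E)-dimethyl[2-methyl-5-(triisopropylsilyl)pent-1-en-4-yn-1-yl]alane | C[Al](C)/C=C(\C)CC#C[Si](C(C)C)(C(C)C)C(C)C | intermediate
6 | (E)-(5-iodo-4-methylpent-4-en-1-yn-1-yl)triisopropylsilane | I/C=C(\C)CC#C[Si](C(C)C)(C(C)C)C(C)C | intermediate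
7 | (4-bromobut-1-yn-1-yl)trimethylsilane | C[Si](C)(C)C#CCCBr | starting material
8 | [4-(trimethylsilyl)but-3-yn-1-yl]zinc bromide | C[Si](C)(C)C#CCC[Zn]Br | intermediate
9 | (E)-triisopropyl[4-methyl-9-(trimethylsilyl)non-4-ene-1,8-diyn-1-yl]silane | C[Si](C)(C)C#CCC/C=C(\C)CC#C[Si](C(C)C)(C(C)C)C(C)C | intermediate
10 | (E)-triisopropyl(4-methylnon-4-ene-1,8-diyn-1-yl)silane | C#CCC/C=C(\C)CC#C[Si](C(C)C)(C(C)C)C(C)C | intermediate
11 | (1E,5E)-[2,6-dimethyl-9-(triisopropylsilyl)nona-1,5-dien-8-yn-1-yl]dimethylalane | C[Al](C)/C=C(\C)CC/C=C(\C)CC#C[Si](C(C)C)(C(C)C)C(C)C | intermediate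
12 | lithium butyl(dimethyl)[(1E,5E)-2,6-dimethyl-9-(triisopropylsilyl)nona-1,5-dien-8-yn-1-yl]alanate | CCCC[Al-](C)(C)/C=C(\C)CC/C=C(\C)CC#C[Si](C(C)C)(C(C)C)C(C)C.[Li+] | intermediate
13 | (3E,7E)-4,8-dimethyl-11-(triisopropylsilyl)undeca-3,7-dien-10-yn-1-ol | OCC/C=C(\C)CC/C=C(\C)CC#C[Si](C(C)C)(C(C)C)C(C)C | intermediate
14 | (3E,7E)-4,8-dimethyl-11-(triisopropylsilyl)undeca-3,7-dien-10-ynal | O=CC/C=C(\C)CC/C=C(\C)CC#C[Si](C(C)C)(C(C)C)C(C)C | intermediate
15 | but-2-yn-1-ol | CC#CCO | starting material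
16 | (but-2-yn-1-yloxy)(tert-butyl)dimethylsilane | CC#CCO[Si](C)(C)C(C)(C)C | intermediate
17 | (E)-[4-(tert-butyldimethylsilyloxy)but-2-en-2-yl]zirconocene chloride | CC(C)(C)[Si](C)(C)OC/C=C(\C)[Zr](Cl)(C1C=CC=C1)C1C=CC=C1 | intermediate
18 | (E)-[4-(tert-butyldimethylsilyloxy)but-2-en-2-yl](methyl)zinc | CC(C)(C)[Si](C)(C)OC/C=C(\C)[Zn]C | intermediate
19 | (2E,4R,6E,10E)-1-(tert-butyldimethylsilyloxy)-3,7,11-trimethyl-14-(triisopropylsilyl)tetradeca-2,6,10-trien-13-yn-4-ol | CC(C)[Si](C(C)C)(C(C)C)C#CC/C(C)=C/CC/C(C)=C/C[C@@H](O)/C(C)=C/CO[Si](C)(C)C(C)(C)C | intermediate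
20 | (2E,4R,6E,10E)-1-(tert-butyldimethylsilyloxy)-3,7,11-trimethyl-14-(triisopropylsilyl)tetradeca-2,6,10-trien-13-yn-4-yl acetate | CC(C)[Si](C(C)C)(C(C)C)C#CC/C(C)=C/CC/C(C)=C/C[C@@H](OC(C)=O)/C(C)=C/CO[Si](C)(C)C(C)(C)C | intermediate
21 | (2E,4R,6E,10E)-4-acetoxy-3,7,11-trimethyltetradeca-2,6,10-trien-13-yn-1-ol | C#CC/C(C)=C/CC/C(C)=C/C[C@@H](OC(C)=O)/C(C)=C/CO | intermediate
22 | (1R,3E,7E)-1-[(2S,3S)-3-(hydroxymethyl)-2-methyloxiran-2-yl]-4,8-dimethylundeca-3,7-dien-10-yn-1-yl acetate | C#CC/C(C)=C/CC/C(C)=C/C[C@@H](OC(C)=O)[C@]1(C)O[C@H]1CO | intermediate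
23 | (1R,3E,7E)-1-[(2S,3R)-3-formyl-2-methyloxiran-2-yl]-4,8-dimethylundeca-3,7-dien-10-yn-1-yl acetate | C#CC/C(C)=C/CC/C(C)=C/C[C@@H](OC(C)=O)[C@]1(C)O[C@H]1C=O | intermediate
24 | dicyclohexyl[(1E)-alkenyl]borane from hydroboration of 23 at C7 | C1CCCCC1B(C2CCCCC2)/C=C/C/C(C)=C/CC/C(C)=C/C[C@@H](OC(C)=O)[C@]3(C)O[C@H]3C=O | intermediate
25 | ethyl[(1E)-alkenyl]zinc corresponding to 24 | CC[Zn]/C=C/C/C(C)=C/CC/C(C)=C/C[C@@H](OC(C)=O)[C@]1(C)O[C@H]1C=O | intermediate
26 | 14-membered allylic alcohol (6S,20R,25S,28S; 7E,11E,16E), 2-hydroxy-6,10,14-trimethyl-15-oxabicyclo[12.1.0]pentadeca-3,6,10-trien-13-yl acetate | O[C@H]1/C=C/C/C(C)=C/CC/C(C)=C/C[C@@H](OC(C)=O)[C@]2(C)O[C@@H]12 | intermediate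
27 | bis-epoxy alcohol (6S,7R,8R,20R,25S,28S), C7–C8 oxirane of 26 | O[C@H]1[C@H]3O[C@@H]3C/C(C)=C/CC/C(C)=C/C[C@@H](OC(C)=O)[C@]2(C)O[C@@H]12 | intermediate
28 | diethylphosphonoacetic acid | CCOP(=O)(CC(=O)O)OCC | starting material
29 | O5-(diethylphosphonoacetyl) ester of 27 | CCOP(=O)(OCC)CC(=O)O[C@H]1[C@H]3O[C@@H]3C/C(C)=C/CC/C(C)=C/C[C@@H](OC(C)=O)[C@]2(C)O[C@@H]12 | intermediate
30 | α-(diethoxyphosphoryl) lactone (target skeleton with P(O)(OEt)2 and H on C2 in place of =CH2; C2 as a mixture) | CCOP(=O)(OCC)C1C(=O)O[C@H]2[C@H]1[C@H](O)C/C(C)=C/CC/C(C)=C/C[C@@H](OC(C)=O)[C@]3(C)O[C@@H]23 | intermediate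
31 | michaolide F | C=C1C(=O)O[C@H]2[C@H]1[C@H](O)C/C(C)=C/CC/C(C)=C/C[C@@H](OC(C)=O)[C@]1(C)O[C@@H]21 | target

## Step count and risks

Total step count: 16. Longest linear sequence: 15 (steps 1–6 and 8–16; step 7 is a one-step branch).

**Step 16 (key step, proposed new method).** The cyclisation may stall because the ester cannot reach the s-cis rotamer, or the carbanion may open the C25–C28 oxirane instead of the C7–C8 oxirane. The fallback uses known chemistry and sets out from 27. The free hydroxy bis-epoxide is treated with lithium trimethyl(trimethylsilylethynyl)aluminate, which is delivered from the C6 aluminium alkoxide to C7 with inversion (C2-selective alkynylation of 2,3-epoxy alcohols) and should give the C7-alkynyl 6,8-diol F1. Buffered fluoride desilylation should give the terminal alkyne F2. Palladium-catalysed cyclocarbonylation of the homopropargylic C6 alcohol (PdCl2, SnCl2, PPh3, CO, MeCN) closes the α-methylene-γ-butyrolactone and comes back to the route at 31. Should the C8 hydroxyl lactonise instead, acid-catalysed translactonisation to the trans-fused C6 lactone is available.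

**Step 13 (macrocyclisation).** Dicyclohexylborane may reduce the epoxy aldehyde in competition with alkyne hydroboration, or intermolecular addition may give oligomers. The fallback sets out from 22. Hydrozirconation–iodination of the terminal alkyne (Cp2Zr(H)Cl, then I2) should give the (E)-vinyl iodide epoxy alcohol F3, and Dess–Martin oxidation the iodo epoxy aldehyde F4. Nozaki–Hiyama–Kishi macrocyclisation (CrCl2, cat. NiCl2, DMSO/THF, high dilution) then closes C6–C7 and comes back at 26, probably as a mixture of C6 epimers, of which step 14 converts only the 6S alcohol.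

**Step 8 (asymmetric alkenylzinc addition).** Hydrozirconation may be poorly regioselective, the enolisable β,γ-unsaturated aldehyde may isomerise, or the facial selectivity may be low. The fallback sets out from 16 and 14. Hydrozirconation–iodination of 16 gives the vinyl iodide (E)-tert-butyl[(3-iodobut-2-en-1-yl)oxy]dimethylsilane F5, which can be purified from its regioisomer. Nozaki–Hiyama–Kishi coupling with 14 gives the racemic allylic alcohol F6, Dess–Martin oxidation the dienone F7, and Corey–Bakshi–Shibata reduction with the (S)-oxazaborolidine (alkenyl as the large group) comes back at 19.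

## Further compounds

F1 | step 16 | C7-(trimethylsilylethynyl) 6,8-diol of the macrocycle (6S,7R,8R,20R,25S,28S) | O[C@H]2[C@H](C#C[Si](C)(C)C)[C@H](O)C/C(C)=C/CC/C(C)=C/C[C@@H](OC(C)=O)[C@]1(C)O[C@@H]21
F2 | step 16 | C7-ethynyl 6,8-diol of the macrocycle | O[C@H]2[C@H](C#C)[C@H](O)C/C(C)=C/CC/C(C)=C/C[C@@H](OC(C)=O)[C@]1(C)O[C@@H]21
F3 | step 13 | (1R,3E,7E,10E)-1-[(2S,3S)-3-(hydroxymethyl)-2-methyloxiran-2-yl]-11-iodo-4,8-dimethylundeca-3,7,10-trien-1-yl acetate | I/C=C/C/C(C)=C/CC/C(C)=C/C[C@@H](OC(C)=O)[C@]1(C)O[C@H]1CO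
F4 | step 13 | (1R,3E,7E,10E)-1-[(2S,3R)-3-formyl-2-methyloxiran-2-yl]-11-iodo-4,8-dimethylundeca-3,7,10-trien-1-yl acetate | I/C=C/C/C(C)=C/CC/C(C)=C/C[C@@H](OC(C)=O)[C@]1(C)O[C@H]1C=O
F5 | step 8 | (E)-tert-butyl[(3-iodobut-2-en-1-yl)oxy]dimethylsilane | CC(C)(C)[Si](C)(C)OC/C=C(\C)I
F6 | step 8 | racemic (2E,6E,10E)-1-(tert-butyldimethylsilyloxy)-3,7,11-trimethyl-14-(triisopropylsilyl)tetradeca-2,6,10-trien-13-yn-4-ol | CC(C)[Si](C(C)C)(C(C)C)C#CC/C(C)=C/CC/C(C)=C/CC(O)/C(C)=C/CO[Si](C)(C)C(C)(C)C
F7 | step 8 | (2E,6E,10E)-1-(tert-butyldimethylsilyloxy)-3,7,11-trimethyl-14-(triisopropylsilyl)tetradeca-2,6,10-trien-13-yn-4-one | CC(C)[Si](C(C)C)(C(C)C)C#CC/C(C)=C/CC/C(C)=C/CC(=O)/C(C)=C/CO[Si](C)(C)C(C)(C)C
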